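**Plan**

1. Numbering: carbocycle C1 (ketone) to C10 (quaternary C–O); C2=C3 is the furanone alkene, C4=C5 the Z-alkene, C6 the ester carbinol, C7/C8 the lactone fusion, C11–C13 the methylene lactone. C1=O and the enol-ether oxygen on C3 are a 1,3-dioxygen pair across C2, which an isoxazoline can carry, and C1 sits on oxygenated C10, whose hydroxyl later closes the furanone.
2. Cuts, from the target backwards: C13 methylene (Mannich base elimination), C6 ester, furanone O–C3 (cyclodehydration of a C10-hydroxy 1,3-diketone), C1–C2 with O–C3 (nitrile oxide plus terminal alkene of the Z-diene), C3–C4 (Stille), C5–C6 (ynone), C7–C8 (aldol).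
3. Forward: the C8–C9–C10–C1 aldehyde is made from (S)-2-methylglycidol; an Evans aldol with a succinate imide closes the trans-γ-lactone; the C6 acyl group becomes the Z-iodo allylic alcohol and then the Z-diene.
4. The C1 nitrile oxide then closes the ten-membered carbocycle and the isoxazoline in one event; N–O cleavage, oxidation and dehydration give the furanone; ester and methylene come last.
5. Stereochemistry: C10 from (S)-2-methylglycidol; C7 and C8 from the (R)-benzyloxazolidinone aldol; C6 from a CBS reduction; Z C4=C5 from anti-hydroiodination and a retentive Stille coupling; the epoxy ester from (R)-2-methylglycidol.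
6. C3 of the isoxazoline and C11 of the Mannich base are transient centres and need no control.

Key step: step 16

Assumption: both enantiomers of 2-methylglycidol are taken as purchasable; each is otherwise one Sharpless epoxidation away from 2-methyl-2-propen-1-ol.

**Route**

Step 1
Reactants: 1 (S)-2-methylglycidol
Product: 2 (R)-2-[(4-methoxybenzyloxy)methyl]-2-methyloxirane
Conditions: NaH, 4-methoxybenzyl chloride, Bu4NI (cat.), THF/DMF, 0 °C to rt
Reagents that add atoms: 4-methoxybenzyl chloride, COc1ccc(CCl)cc1
Why: Williamson etherification of the primary alkoxide should proceed cleanly, and the Payne shift open to this epoxy alkoxide is degenerate, so the quaternary centre is untouched.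

Step 2
Reactants: 2 (R)-2-[(4-methoxybenzyloxy)methyl]-2-methyloxirane; 3 vinylmagnesium bromide
Product: 4 (R)-1-(4-methoxybenzyloxy)-2-methylpent-4-en-2-ol
Conditions: CuI (cat.), THF, −30 to 0 °C
Reagents that add atoms: none
Why: Copper-catalysed Grignard opening of a 2,2-disubstituted epoxide occurs by SN2 attack at the CH2 terminus, so the C10 carbinol centre keeps its configuration.

Step 3
Reactants: 4 (R)-1-(4-methoxybenzyloxy)-2-methylpent-4-en-2-ol
Product: 5 triethylsilyl ether of 4
Conditions: Et3SiOTf, 2,6-lutidine, CH2Cl2, −78 to 0 °C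
Reagents that add atoms: triethylsilyl triflate, CC[Si](CC)(CC)OS(=O)(=O)C(F)(F)F
Why: Silyl triflate with lutidine is the standard silylation of a tertiary alcohol.

Step 4
Reactants: 5 triethylsilyl ether of 4
Product: 6 (R)-4-(4-methoxybenzyloxy)-3-methyl-3-(triethylsilyloxy)butanal
Conditions: OsO4 (cat.), NaIO4, 2,6-lutidine, dioxane/H2O, rt
Reagents that add atoms: sodium periodate (oxygen relayed by OsO4), [Na+].[O-]I(=O)(=O)=O
Why: Lemieux–Johnson cleavage of the terminal alkene should give the C8 aldehyde while the anisyl ring, which ozone could attack, is left alone.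

Step 5
Reactants: 7 (R)-4-benzyloxazolidin-2-one; 8 methyl 4-chloro-4-oxobutanoate
Product: 9 (R)-4-benzyl-3-(4-methoxy-4-oxobutanoyl)oxazolidin-2-one
Conditions: n-BuLi, THF, −78 °C; then 8, −78 to 0 °C
Reagents that add atoms: none
Why: N-acylation of the lithiated oxazolidinone with an acid chloride is the standard entry to Evans imides.

Step 6
Reactants: 9 (R)-4-benzyl-3-(4-methoxy-4-oxobutanoyl)oxazolidin-2-one; 6 (R)-4-(4-methoxybenzyloxy)-3-methyl-3-(triethylsilyloxy)butanal
Product: 12 trans-lactone imide (7R,8S,10R), via boron enolate 10 (not isolated), via aldol adduct 11 (not isolated)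
Conditions: Bu2BOTf, i-Pr2NEt, CH2Cl2, 0 °C; then 6, −78 to 0 °C; H2O2, MeOH, pH 7 buffer; PPTS (cat.), CH2Cl2, rt
Reagents that add atoms: none
Why: Evans syn-aldol through the Z-boron enolate and a Zimmerman–Traxler transition state, in which the (R)-benzyl auxiliary overrides the remote C10 centre and sets 7R,8S, after which the γ-hydroxy ester lactonises so that the 7,8-syn adduct becomes the trans-lactone.

Step 7
Reactants: 12 trans-lactone imide (7R,8S,10R)
Product: 13 trans-lactone C6 carboxylic acid (7R,8S,10R)
Conditions: LiOH, H2O2, THF/H2O, 0 °C; Na2SO3; then 1 M HCl to pH 3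
Reagents that add atoms: hydrogen peroxide, OO
Why: Lithium hydroperoxide cleaves the exocyclic imide carbonyl selectively, and any lactone that opens should re-close on acidification.

Step 8
Reactants: 13 trans-lactone C6 carboxylic acid (7R,8S,10R); 14 tributyl(prop-1-yn-1-yl)stannane
Product: 16 lactone ynone (C6 ketone bearing the prop-1-ynyl group), via acid chloride 15 (not isolated)
Conditions: 1-chloro-N,N,2-trimethylprop-1-en-1-amine, CH2Cl2, 0 °C to rt; then 14, PdCl2(PPh3)2 (cat.), ClCH2CH2Cl, 65 °C
Reagents that add atoms: none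
Why: Neutral acid chloride formation followed by a Stille acylation with the alkynylstannane should give the ynone without base, which matters because C7–H now lies between a carbonyl and the β-acyloxy C8.

Step 9
Reactants: 16 lactone ynone
Product: 17 lactone (Z)-β-iodoenone (iodine on C4, cis to C6)
Conditions: LiI, AcOH, MeCN, rt
Reagents that add atoms: lithium iodide, [Li+].[I-]
Why: Conjugate hydroiodination of an ynone is a kinetic anti addition of HI and should place iodine on C4 cis to the C6 carbonyl.

Step 10
Reactants: 17 lactone (Z)-β-iodoenone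
Product: 18 (Z)-iodo allylic alcohol (C6–O, C7–C11 and C8–O all syn along the C5–C9 chain)
Conditions: (R)-2-methyl-CBS-oxazaborolidine, catecholborane, toluene, −78 °C
Reagents that add atoms: none
Why: In this Corey–Bakshi–Shibata reduction the iodoalkenyl group should take the large-substituent role, so the (R)-catalyst delivers hydride to the face giving the drawn C6 carbinol, and the lactone is not reduced at −78 °C.

Step 11
Reactants: 18 (Z)-iodo allylic alcohol
Product: 19 C6 tert-butyldimethylsilyl ether of 18
Conditions: t-BuMe2SiOTf, 2,6-lutidine, CH2Cl2, −78 to 0 °C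
Reagents that add atoms: tert-butyldimethylsilyl triflate, CC(C)(C)[Si](C)(C)OS(=O)(=O)C(F)(F)F
Why: Silyl triflate silylation of a hindered secondary allylic alcohol is routine.

Step 12
Reactants: 19 C6 tert-butyldimethylsilyl ether of 18
Product: 20 C1 primary alcohol
Conditions: DDQ, CH2Cl2/pH 7 buffer, 0 °C
Reagents that add atoms: none
Why: Oxidative cleavage of the 4-methoxybenzyl ether by DDQ is orthogonal to both silyl ethers, the lactone and the electron-poor vinyl iodide.

Step 13
Reactants: 20 C1 primary alcohol
Product: 21 C1 aldehyde with the vinyl iodide retained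
Conditions: Dess–Martin periodinane, CH2Cl2, 0 °C to rt
Reagents that add atoms: none
Why: Dess–Martin oxidation of the neopentyl-type alcohol gives an aldehyde with no α-hydrogen, so C10 cannot epimerise.

Step 14
Reactants: 21 C1 aldehyde with the vinyl iodide retained; 22 tributyl(vinyl)stannane
Product: 23 Z-diene aldehyde
Conditions: Pd2(dba)3 (cat.), AsPh3, CuI, NMP, rt
Reagents that add atoms: none
Why: Stille coupling proceeds with retention of alkene geometry, copper co-catalysis should let the hindered trisubstituted iodide couple at room temperature, and the aldehyde is tolerated.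

Step 15
Reactants: 23 Z-diene aldehyde
Product: 24 lactone Z-diene aldoxime
Conditions: NH2OH·HCl, pyridine, EtOH, 0 °C to rt
Reagents that add atoms: hydroxylamine hydrochloride, NO.Cl
Why: Oxime condensation of the aldehyde is straightforward, and the oxime geometry is immaterial for nitrile oxide generation.

Step 16
Reactants: 24 lactone Z-diene aldoxime
Product: 27 isoxazoline-bridged cyclodecene lactone, via hydroximoyl chloride 25 (not isolated), via nitrile oxide 26 (not isolated)
Conditions: N-chlorosuccinimide, pyridine (cat.), CHCl3, rt; then syringe-pump addition to Et3N, toluene, 70 °C, final 0.002 M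
Reagents that add atoms: none
Why: N-chlorosuccinimide converts the aldoxime into the hydroximoyl chloride, from which Et3N releases the C1 nitrile oxide slowly at high dilution, and the dipole then adds in a concerted, suprafacial [3+2] fashion to the terminal C2=C3 bond of the Z-diene. The closest known reaction type is the intramolecular nitrile oxide–alkene cycloaddition used as a masked aldol for medium and large carbocycles. The ten-membered carbocycle closes by C1–C2 bond formation in the bridged mode (dipole carbon to the alkene terminus, so C1, C2 and C3 all lie in the ring), and the isoxazoline closes in the same event through the O–C3 bond. The new C3 centre is fixed by whichever face of the vinyl group the tether can reach, as dictated by the trans-lactone, the Z C4=C5 bond and the C6 silyloxy group; it is drawn 3R, but either epimer serves because C3 becomes sp2 in step 19. The step needs carbon-to-C2 regiochemistry, attack at the vinyl group and not at C4=C5, and cyclisation ahead of furoxan dimerisation: the first is the innate preference of nitrile oxides for monosubstituted alkenes, the second rests on the much lower reactivity of the trisubstituted alkene and the absence of the C11 methylene, and the third on the quaternary silyloxy-bearing C10 shielding the dipole while the lactone and Z-alkene turn the chain ends towards each other.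

Step 17
Reactants: 27 isoxazoline-bridged cyclodecene lactone
Product: 28 C11 dimethylaminomethyl lactone (Mannich base) of 27
Conditions: LDA, THF, −78 °C; then Eschenmoser's salt, −78 to 0 °C
Reagents that add atoms: dimethylmethylideneammonium iodide, C=[N+](C)C.[I-]
Why: Mannich alkylation of the lactone enolate, the most acidic site, installs C13 as a latent methylene that is not a Michael acceptor, with the electrophile expected anti to the C7 substituent at a C11 centre that is later destroyed.

Step 18
Reactants: 28 C11 dimethylaminomethyl lactone of 27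
Product: 29 β-hydroxy ketone (C1 ketone, C3 carbinol)
Conditions: Mo(CO)6, MeCN/H2O, 80 °C
Reagents that add atoms: water, O
Why: Mo(CO)6-mediated reductive N–O cleavage followed by hydrolysis of the β-hydroxy imine unmasks the aldol and spares the trisubstituted alkene, the lactone and the silyl ethers.

Step 19
Reactants: 29 β-hydroxy ketone
Product: 30 1,3-diketone (C1 and C3)
Conditions: Dess–Martin periodinane, CH2Cl2, 0 °C to rt
Reagents that add atoms: none
Why: Dess–Martin oxidation of a β-hydroxy ketone to the β-diketone is well known and erases the C3 centre.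

Step 20
Reactants: 30 1,3-diketone
Product: 32 furanone Mannich base with C6 silyl ether, via hydroxy diketone 31 (not isolated)
Conditions: TsOH·H2O, THF/H2O, rt
Reagents that add atoms: none
Why: Acid hydrolysis of the tertiary triethylsilyl ether, 5-exo hemiketalisation of the C10 hydroxyl onto the C3 carbonyl and dehydration is the classical furan-3(2H)-one synthesis from α'-hydroxy 1,3-diketones, and the secondary tert-butyldimethylsilyl ether should hydrolyse far more slowly.

Step 21
Reactants: 32 furanone Mannich base with C6 silyl ether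
Product: 33 C6 alcohol
Conditions: HF·pyridine, pyridine, THF, 0 °C to rt
Reagents that add atoms: none
Why: Buffered HF·pyridine desilylation avoids both strong acid and free alkoxide, so the furanone and the 8,12-lactone should stay in place.

Step 22
Reactants: 34 (R)-2-methylglycidol
Product: 35 (S)-2-methyloxirane-2-carboxylic acid
Conditions: RuCl3 (cat.), NaIO4, MeCN/EtOAc/H2O, 0 °C to rt
Reagents that add atoms: water, O
Why: RuO4-catalysed oxidation of a primary epoxy alcohol to the epoxy acid tolerates the oxirane, and the quaternary centre cannot epimerise (the descriptor changes from R to S only through CIP priorities).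

Step 23
Reactants: 33 C6 alcohol; 35 (S)-2-methyloxirane-2-carboxylic acid
Product: 37 C6 (S)-2-methylglycidate ester Mannich base, via mixed anhydride 36 (not isolated)
Conditions: 2,4,6-trichlorobenzoyl chloride, Et3N, THF, 0 °C; then 33, DMAP, toluene, rt
Reagents that add atoms: none
Why: Yamaguchi esterification is suited to hindered secondary alcohols, the epoxy acid has no α-hydrogen to lose, and the tertiary amine cannot be acylated.

Step 24
Reactants: 37 C6 (S)-2-methylglycidate ester Mannich base
Product: 39 target (6R,7R,8S,10R; epoxide 2S), via ammonium iodide 38 (not isolated)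
Conditions: MeI, THF, rt; then NaHCO3 (aq), CH2Cl2, rt
Reagents that add atoms: none
Why: Quaternisation and E1cB elimination of the β-ammonium lactone is the second half of the Eschenmoser methylenation and unveils the α-methylene lactone last under conditions the epoxy ester and furanone tolerate.

**Compound list**

1 | (S)-2-methylglycidol | OC[C@@]1(C)CO1 | starting material
2 | (R)-2-[(4-methoxybenzyloxy)methyl]-2-methyloxirane | COc1ccc(COC[C@@]2(C)CO2)cc1 | intermediate
3 | vinylmagnesium bromide | C=C[Mg]Br | starting material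
4 | (R)-1-(4-methoxybenzyloxy)-2-methylpent-4-en-2-ol | C=CC[C@@](C)(O)COCc1ccc(OC)cc1 | intermediate
5 | triethylsilyl ether of 4 | C=CC[C@@](C)(O[Si](CC)(CC)CC)COCc1ccc(OC)cc1 | intermediate
6 | (R)-4-(4-methoxybenzyloxy)-3-methyl-3-(triethylsilyloxy)butanal (C8 aldehyde carrying C9, C10, C1) | O=CC[C@@](C)(O[Si](CC)(CC)CC)COCc1ccc(OC)cc1 | intermediate
7 | (R)-4-benzyloxazolidin-2-one | O=C1OC[C@@H](Cc2ccccc2)N1 | starting material
8 | methyl 4-chloro-4-oxobutanoate | COC(=O)CCC(Cl)=O | starting material
9 | (R)-4-benzyl-3-(4-methoxy-4-oxobutanoyl)oxazolidin-2-one | COC(=O)CCC(=O)N1[C@H](Cc2ccccc2)COC1=O | intermediate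
10 | Z-dibutylboron enolate of 9 (enolised at C7) | COC(=O)C/C=C(\OB(CCCC)CCCC)N1[C@H](Cc2ccccc2)COC1=O | intermediate
11 | syn-aldol adduct (7R,8S,10R), open-chain methyl ester with free C8 hydroxyl | COC(=O)C[C@@H](C(=O)N1[C@H](Cc2ccccc2)COC1=O)[C@@H](O)C[C@@](C)(O[Si](CC)(CC)CC)COCc1ccc(OC)cc1 | intermediate
12 | trans-lactone imide (7R,8S,10R): γ-lactone closed from C8–O to C12, acyl oxazolidinone (C6) on C7, CH2–C(Me)(OSiEt3)–CH2O-(4-methoxybenzyl) chain on C8 | C1C(=O)O[C@@H](C[C@@](C)(O[Si](CC)(CC)CC)COCc2ccc(OC)cc2)[C@@H]1C(=O)N3[C@H](Cc4ccccc4)COC3=O | intermediate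
13 | trans-lactone C6 carboxylic acid (7R,8S,10R) | C1C(=O)O[C@@H](C[C@@](C)(O[Si](CC)(CC)CC)COCc2ccc(OC)cc2)[C@@H]1C(=O)O | intermediate
14 | tributyl(prop-1-yn-1-yl)stannane | CC#C[Sn](CCCC)(CCCC)CCCC | starting material
15 | lactone C6 acid chloride | C1C(=O)O[C@@H](C[C@@](C)(O[Si](CC)(CC)CC)COCc2ccc(OC)cc2)[C@@H]1C(Cl)=O | intermediate
16 | lactone ynone (C6 ketone, C5≡C4–CH3) | C1C(=O)O[C@@H](C[C@@](C)(O[Si](CC)(CC)CC)COCc2ccc(OC)cc2)[C@@H]1C(=O)C#CC | intermediate
17 | lactone (Z)-β-iodoenone (iodine on C4, cis to C6) | C1C(=O)O[C@@H](C[C@@](C)(O[Si](CC)(CC)CC)COCc2ccc(OC)cc2)[C@@H]1C(=O)/C=C(C)\I | intermediate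
18 | (Z)-iodo allylic alcohol (C6–O, C7–C11, C8–O all syn) | C1C(=O)O[C@@H](C[C@@](C)(O[Si](CC)(CC)CC)COCc2ccc(OC)cc2)[C@@H]1[C@H](O)/C=C(C)\I | intermediate
19 | C6 tert-butyldimethylsilyl ether of 18 | C1C(=O)O[C@@H](C[C@@](C)(O[Si](CC)(CC)CC)COCc2ccc(OC)cc2)[C@@H]1[C@H](O[Si](C)(C)C(C)(C)C)/C=C(C)\I | intermediate
20 | C1 primary alcohol | C1C(=O)O[C@@H](C[C@@](C)(O[Si](CC)(CC)CC)CO)[C@@H]1[C@H](O[Si](C)(C)C(C)(C)C)/C=C(C)\I | intermediate
21 | C1 aldehyde with the vinyl iodide retained | C1C(=O)O[C@@H](C[C@@](C)(O[Si](CC)(CC)CC)C=O)[C@@H]1[C@H](O[Si](C)(C)C(C)(C)C)/C=C(C)\I | intermediate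
22 | tributyl(vinyl)stannane | C=C[Sn](CCCC)(CCCC)CCCC | starting material
23 | Z-diene aldehyde | C1C(=O)O[C@@H](C[C@@](C)(O[Si](CC)(CC)CC)C=O)[C@@H]1[C@H](O[Si](C)(C)C(C)(C)C)/C=C(C)\C=C | intermediate
24 | lactone Z-diene aldoxime (oxime geometry not specified) | C1C(=O)O[C@@H](C[C@@](C)(O[Si](CC)(CC)CC)C=NO)[C@@H]1[C@H](O[Si](C)(C)C(C)(C)C)/C=C(C)\C=C | intermediate
25 | C1 hydroximoyl chloride | C1C(=O)O[C@@H](C[C@@](C)(O[Si](CC)(CC)CC)C(Cl)=NO)[C@@H]1[C@H](O[Si](C)(C)C(C)(C)C)/C=C(C)\C=C | intermediate
26 | C1 nitrile oxide | C1C(=O)O[C@@H](C[C@@](C)(O[Si](CC)(CC)CC)C#[N+][O-])[C@@H]1[C@H](O[Si](C)(C)C(C)(C)C)/C=C(C)\C=C | intermediate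
27 | isoxazoline-bridged cyclodecene lactone (C1=N–O–C3 bridge, C3 drawn R) | C1C(=O)O[C@H]2C[C@@](C)(O[Si](CC)(CC)CC)C3=NO[C@H](C3)/C(C)=C\[C@@H](O[Si](C)(C)C(C)(C)C)[C@H]12 | intermediate
28 | C11 dimethylaminomethyl lactone of 27 (C13 trans to C6 on the lactone) | CN(C)C[C@H]1C(=O)O[C@H]2C[C@@](C)(O[Si](CC)(CC)CC)C3=NO[C@H](C3)/C(C)=C\[C@@H](O[Si](C)(C)C(C)(C)C)[C@H]12 | intermediate
29 | β-hydroxy ketone (C1 ketone, C3 carbinol) | CN(C)C[C@H]1C(=O)O[C@H]2C[C@@](C)(O[Si](CC)(CC)CC)C(=O)C[C@@H](O)/C(C)=C\[C@@H](O[Si](C)(C)C(C)(C)C)[C@H]12 | intermediate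
30 | 1,3-diketone (C1, C3) | CN(C)C[C@H]1C(=O)O[C@H]2C[C@@](C)(O[Si](CC)(CC)CC)C(=O)CC(=O)/C(C)=C\[C@@H](O[Si](C)(C)C(C)(C)C)[C@H]12 | intermediate
31 | C10-hydroxy 1,3-diketone (in equilibrium with its C3 hemiketal) | CN(C)C[C@H]1C(=O)O[C@H]2C[C@@](C)(O)C(=O)CC(=O)/C(C)=C\[C@@H](O[Si](C)(C)C(C)(C)C)[C@H]12 | intermediate
32 | furanone Mannich base with C6 tert-butyldimethylsilyl ether | CN(C)C[C@H]1C(=O)O[C@H]2C[C@@]3(C)OC(=CC3=O)/C(C)=C\[C@@H](O[Si](C)(C)C(C)(C)C)[C@H]12 | intermediate
33 | C6 alcohol | CN(C)C[C@H]1C(=O)O[C@H]2C[C@@]3(C)OC(=CC3=O)/C(C)=C\[C@@H](O)[C@H]12 | intermediate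
34 | (R)-2-methylglycidol | OC[C@]1(C)CO1 | starting material
35 | (S)-2-methyloxirane-2-carboxylic acid | OC(=O)[C@]1(C)CO1 | intermediate
36 | mixed anhydride of 35 with 2,4,6-trichlorobenzoic acid | O=C(OC(=O)c1c(Cl)cc(Cl)cc1Cl)[C@]2(C)CO2 | intermediate
37 | C6 (S)-2-methylglycidate ester Mannich base | CN(C)C[C@H]1C(=O)O[C@H]2C[C@@]3(C)OC(=CC3=O)/C(C)=C\[C@@H](OC(=O)[C@]3(C)CO3)[C@H]12 | intermediate
38 | trimethylammonium iodide of 37 | C[N+](C)(C)C[C@H]1C(=O)O[C@H]2C[C@@]3(C)OC(=CC3=O)/C(C)=C\[C@@H](OC(=O)[C@]3(C)CO3)[C@H]12.[I-] | intermediate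
39 | CNP0321429.1 (6R,7R,8S,10R; epoxide 2S) | C=C1C(=O)O[C@H]2C[C@@]3(C)OC(=CC3=O)/C(C)=C\[C@@H](OC(=O)[C@]3(C)CO3)[C@H]12 | target

**Step count**

Total steps: 24. Longest linear sequence: 22 (steps 1–4, 6–21, 23, 24); steps 5 and 22 are side branches.

**Steps most likely to fail**

Step 16. The nitrile oxide may dimerise to furoxans faster than the entropically costly ten-ring closure, or it may add to the nearer trisubstituted C4=C5 bond in a seven-ring fused mode. The fallback closes the ring at C3–C4 by an intramolecular Nozaki–Hiyama–Kishi reaction and sets out from aldehyde 21, which still carries the vinyl iodide. Indium-mediated Barbier allylation of the C1 aldehyde (allyl bromide, In, THF/H2O) should give the homoallylic alcohol F1. Lemieux–Johnson cleavage of its terminal alkene should give the β-hydroxy aldehyde F2. CrCl2 with catalytic NiCl2 in DMSO/THF at high dilution should then join C4 to the C3 aldehyde and give the macrocyclic 1,3-diol F3, whose C1 and C3 carbinol configurations do not matter. Excess LDA followed by Eschenmoser's salt should give the Mannich diol F4, and Dess–Martin oxidation of both carbinols returns to the route at diketone 30.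

Step 10. Facial selectivity may be poor because the branched C7 substituent competes with the iodoalkenyl group for the large-substituent role at the oxazaborolidine. The fallback sets out from ynone 16, where the alkyne is unambiguously the small group. Noyori transfer hydrogenation with RuCl[(S,S)-TsDPEN](p-cymene) in i-PrOH should give the propargylic alcohol F5 under reagent control. Hydroxyl-directed trans-hydrosilylation with benzyldimethylsilane and [Cp*Ru(MeCN)3]PF6 should place silicon on the distal carbon, cis to C6, giving the (Z)-vinylsilane F6. Iododesilylation with N-iodosuccinimide in (CF3)2CHOH proceeds with retention and returns to the route at iodo allylic alcohol 18.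

Step 20. Under aqueous acid the C6 silyl ether may be lost, after which the freed hydroxyl can translactonise onto C12, or the β-diketone may suffer retro-Claisen cleavage before the hemiketal dehydrates. The fallback sets out from aldol 29 and separates the three events. Buffered HF·pyridine in pyridine/THF should remove only the tertiary triethylsilyl group and give the dihydroxy ketone F7. Dess–Martin oxidation then gives hydroxy diketone 31 as its hemiketal under neutral conditions, and dehydration with PPTS in dry toluene returns to the route at furanone 32.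

**Further compounds**

F1 | step 16 | C1 homoallylic alcohol from allylation of 21 (C1 carbinol unspecified) | C1C(=O)O[C@@H](C[C@@](C)(O[Si](CC)(CC)CC)C(O)CC=C)[C@@H]1[C@H](O[Si](C)(C)C(C)(C)C)/C=C(C)\I
F2 | step 16 | β-hydroxy aldehyde (C1 carbinol, C3 aldehyde, vinyl iodide) | C1C(=O)O[C@@H](C[C@@](C)(O[Si](CC)(CC)CC)C(O)CC=O)[C@@H]1[C@H](O[Si](C)(C)C(C)(C)C)/C=C(C)\I
F3 | step 16 | macrocyclic C1,C3-diol | C1C(=O)O[C@H]2C[C@@](C)(O[Si](CC)(CC)CC)C(O)CC(O)/C(C)=C\[C@@H](O[Si](C)(C)C(C)(C)C)[C@H]12
F4 | step 16 | C11 dimethylaminomethyl derivative of the macrocyclic diol | CN(C)C[C@H]1C(=O)O[C@H]2C[C@@](C)(O[Si](CC)(CC)CC)C(O)CC(O)/C(C)=C\[C@@H](O[Si](C)(C)C(C)(C)C)[C@H]12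
F5 | step 10 | lactone (S)-propargylic alcohol at C6 | C1C(=O)O[C@@H](C[C@@](C)(O[Si](CC)(CC)CC)COCc2ccc(OC)cc2)[C@@H]1[C@H](O)C#CC
F6 | step 10 | (Z)-C4-benzyldimethylsilyl allylic alcohol | C1C(=O)O[C@@H](C[C@@](C)(O[Si](CC)(CC)CC)COCc2ccc(OC)cc2)[C@@H]1[C@H](O)/C=C(C)\[Si](C)(C)Cc3ccccc3
F7 | step 20 | C3,C10-dihydroxy C1 ketone with C6 silyl ether | CN(C)C[C@H]1C(=O)O[C@H]2C[C@@](C)(O)C(=O)C[C@@H](O)/C(C)=C\[C@@H](O[Si](C)(C)C(C)(C)C)[C@H]12
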